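Both aryl halves of this depside are the same 6-(2-oxononyl)-β-resorcylate, so the route rests on one disconnection: the C1–C6 bond of ring A, formed by isomerising a 4-pyrone into a benzene ring. The key step exploits the alternating pattern of ring A (ester carbon on C1, hydroxyls on C2 and C4, carbon arm on C6), which is that of a 3,5,7-trioxo ester. In one operation base opens the pyranone and an aldol–dehydration closes the carbocycle. The precursor is a pyran-4-one carrying a methyl acetate arm at C2 and a dioxolane-masked 2-oxononyl arm at C6. The resulting phenol serves as ring A and, after benzylation and saponification, as ring B.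

Key step: step 4

Remark on the chemistry: the target has no stereocentre; the only stereocentres in the route are those of the transient aldol carbinol 8, which forms as a mixture and loses both on aromatisation.

Step 1
Reactants: 1 2,6-dimethyl-4H-pyran-4-one (about 2 equiv); 2 methyl octanoate
Product: 3 2-methyl-6-(2-oxononyl)-4H-pyran-4-one
Conditions: LiN(SiMe3)2 (1 equiv per 1), THF, −78 °C; then 2, −78 to −30 °C; AcOH quench
Reagents that add atoms: none
Why: Lateral deprotonation of the vinylogous methyl ketone gives a dienolate that should undergo a crossed Claisen-type C-acylation with the ester, the second equivalent of carbanion taking the proton of the more acidic product so that acylation stops at the mono-ketone.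

Step 2
Reactants: 3 2-methyl-6-(2-oxononyl)-4H-pyran-4-one
Product: 4 2-[(2-heptyl-1,3-dioxolan-2-yl)methyl]-6-methyl-4H-pyran-4-one
Conditions: ethylene glycol, TsOH·H2O (cat.), benzene, reflux, Dean–Stark
Reagents that add atoms: ethylene glycol, OCCO
Why: Acid-catalysed ketalisation with azeotropic removal of water should convert only the side-chain ketone, because the C4 carbonyl of the pyranone is a vinylogous ester and does not ketalise.

Step 3
Reactants: 4 2-[(2-heptyl-1,3-dioxolan-2-yl)methyl]-6-methyl-4H-pyran-4-one; 5 dimethyl carbonate
Product: 6 methyl 2-[6-[(2-heptyl-1,3-dioxolan-2-yl)methyl]-4-oxo-4H-pyran-2-yl]acetate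
Conditions: LiN(SiMe3)2 (2.2 equiv), THF, −78 °C; then 5, −78 to 0 °C; AcOH quench
Reagents that add atoms: none
Why: Kinetic lateral metalation by the bulky amide should occur at the unhindered methyl and not at the neopentyl-like CH2 next to the dioxolane, and the carbanion is methoxycarbonylated (Claisen-type acylation by a carbonate), the second equivalent of base deprotonating the product and so preventing double acylation.

Step 4
Reactants: 6 methyl 2-[6-[(2-heptyl-1,3-dioxolan-2-yl)methyl]-4-oxo-4H-pyran-2-yl]acetate
Product: 9 methyl 2-[(2-heptyl-1,3-dioxolan-2-yl)methyl]-4,6-dihydroxybenzoate, via open-chain triketo ester 7 (not isolated), via cyclic aldol carbinol 8 (not isolated)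
Conditions: KOH (3 equiv), MeOH, 0 °C to rt, under N2; then AcOH to pH 6
Reagents that add atoms: none
Why: Hydroxide adds to C6 of the pyranone (C2 is switched off because its acetate arm is present as the enolate), the hemiketal collapses and the ring opens to the enolate of trioxo ester 7, whose C2 carbanion, flanked by the ester and the C3 ketone, adds to the C7 carbonyl to give carbinol 8, which loses water and tautomerises to the arene. The closest known reaction type is the base-induced conversion of (4-oxo-4H-pyran-2-yl)acetates into orsellinates, in essence an intramolecular aldol condensation with aromatisation. The one ring is closed in a 6-(enolexo)-exo-trig mode, and this makes the C1–C6 bond of ring A. No stereocentre remains, since the two of 8 vanish on dehydration. The selectivity needed is carbon-to-ketone closure by C2 in preference to carbon-to-ester (Claisen) closure by C6, which would give an acylphloroglucinol, together with non-participation of the side-chain carbonyl; the higher acidity of the ester-flanked CH2, a non-chelating potassium counter-ion in methanol and the dioxolane should secure this. Methanol makes ester exchange degenerate, and the product, held as its phenoxide, should resist saponification at room temperature.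

Step 5
Reactants: 9 methyl 2-[(2-heptyl-1,3-dioxolan-2-yl)methyl]-4,6-dihydroxybenzoate (the portion destined for ring B)
Product: 10 methyl 2,4-bis(benzyloxy)-6-[(2-heptyl-1,3-dioxolan-2-yl)methyl]benzoate
Conditions: BnBr (2.4 equiv), K2CO3, DMF, 60 °C
Reagents that add atoms: benzyl bromide, BrCc1ccccc1
Why: Williamson etherification of both phenoxides, the hydrogen-bonded 2-OH being driven to react by excess bromide in warm DMF, while ester and ketal are inert to carbonate.

Step 6
Reactants: 10 methyl 2,4-bis(benzyloxy)-6-[(2-heptyl-1,3-dioxolan-2-yl)methyl]benzoate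
Product: 11 2,4-bis(benzyloxy)-6-[(2-heptyl-1,3-dioxolan-2-yl)methyl]benzoic acid
Conditions: KOH (excess), DMSO/H2O (4:1), 90 °C; then cold 1 M HCl to pH 4
Reagents that add atoms: potassium hydroxide, [K+].[OH-]
Why: Saponification of the hindered 2,6-disubstituted benzoate needs forcing hydroxide, which benzyl ethers and the dioxolane tolerate, and brief cold acidification should free the acid without opening the ketal.

Step 7
Reactants: 11 2,4-bis(benzyloxy)-6-[(2-heptyl-1,3-dioxolan-2-yl)methyl]benzoic acid; 9 methyl 2-[(2-heptyl-1,3-dioxolan-2-yl)methyl]-4,6-dihydroxybenzoate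
Product: 12 methyl 4-{[2,4-bis(benzyloxy)-6-[(2-heptyl-1,3-dioxolan-2-yl)methyl]benzoyl]oxy}-2-[(2-heptyl-1,3-dioxolan-2-yl)methyl]-6-hydroxybenzoate
Conditions: DCC, DMAP (cat.), CH2Cl2, 0 °C to rt
Reagents that add atoms: none
Why: Steglich esterification (carbodiimide activation, acyl transfer by DMAP) should acylate the free 4-OH of 9 and spare the 2-OH, which is hydrogen-bonded to and flanked by the ester carbonyl; both ketones are still ketals, so no enolate can attack the new aryl ester.

Step 8
Reactants: 12 methyl 4-{[2,4-bis(benzyloxy)-6-[(2-heptyl-1,3-dioxolan-2-yl)methyl]benzoyl]oxy}-2-[(2-heptyl-1,3-dioxolan-2-yl)methyl]-6-hydroxybenzoate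
Product: 13 methyl 4-{[2,4-bis(benzyloxy)-6-(2-oxononyl)benzoyl]oxy}-2-hydroxy-6-(2-oxononyl)benzoate
Conditions: 2 M aq. HCl, THF, rt
Reagents that add atoms: water, O
Why: Acid-catalysed ketal hydrolysis of both dioxolanes; in dilute acid at room temperature the aryl ester, methyl ester and benzyl ethers should survive, and ring B still carries its 2-benzyloxy group, so the depside carbonyl is not hydrogen-bond activated toward enol lactonisation.

Step 9
Reactants: 13 methyl 4-{[2,4-bis(benzyloxy)-6-(2-oxononyl)benzoyl]oxy}-2-hydroxy-6-(2-oxononyl)benzoate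
Product: 14 methyl 4-{[2,4-dihydroxy-6-(2-oxononyl)benzoyl]oxy}-2-hydroxy-6-(2-oxononyl)benzoate (CNP0110390.0)
Conditions: H2 (1 atm), 10% Pd/C, EtOAc, rt
Reagents that add atoms: none
Why: Catalytic hydrogenolysis of the two benzyl ethers over Pd/C is neutral and should leave the aliphatic ketones, both esters and the arenes untouched, so the route ends without acid or base.

Compound list
1 | 2,6-dimethyl-4H-pyran-4-one | CC1=CC(=O)C=C(C)O1 | starting material
2 | methyl octanoate | CCCCCCCC(=O)OC | starting material
3 | 2-methyl-6-(2-oxononyl)-4H-pyran-4-one | CC1=CC(=O)C=C(CC(=O)CCCCCCC)O1 | intermediate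
4 | 2-[(2-heptyl-1,3-dioxolan-2-yl)methyl]-6-methyl-4H-pyran-4-one | CC1=CC(=O)C=C(CC2(CCCCCCC)OCCO2)O1 | intermediate
5 | dimethyl carbonate | COC(=O)OC | starting material
6 | methyl 2-[6-[(2-heptyl-1,3-dioxolan-2-yl)methyl]-4-oxo-4H-pyran-2-yl]acetate | COC(=O)CC1=CC(=O)C=C(CC2(CCCCCCC)OCCO2)O1 | intermediate
7 | methyl 8-(2-heptyl-1,3-dioxolan-2-yl)-3,5,7-trioxooctanoate (open-chain triketo ester, not isolated) | COC(=O)CC(=O)CC(=O)CC(=O)CC1(CCCCCCC)OCCO1 | intermediate
8 | methyl 2-[(2-heptyl-1,3-dioxolan-2-yl)methyl]-2-hydroxy-4,6-dioxocyclohexane-1-carboxylate (cyclic aldol carbinol, mixture of diastereomers, not isolated) | COC(=O)C1C(=O)CC(=O)CC1(O)CC1(CCCCCCC)OCCO1 | intermediate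
9 | methyl 2-[(2-heptyl-1,3-dioxolan-2-yl)methyl]-4,6-dihydroxybenzoate (ring A phenol ketal) | COC(=O)c1c(O)cc(O)cc1CC1(CCCCCCC)OCCO1 | intermediate
10 | methyl 2,4-bis(benzyloxy)-6-[(2-heptyl-1,3-dioxolan-2-yl)methyl]benzoate | COC(=O)c1c(OCc2ccccc2)cc(OCc2ccccc2)cc1CC1(CCCCCCC)OCCO1 | intermediate
11 | 2,4-bis(benzyloxy)-6-[(2-heptyl-1,3-dioxolan-2-yl)methyl]benzoic acid | OC(=O)c1c(OCc2ccccc2)cc(OCc2ccccc2)cc1CC1(CCCCCCC)OCCO1 | intermediate
12 | methyl 4-{[2,4-bis(benzyloxy)-6-[(2-heptyl-1,3-dioxolan-2-yl)methyl]benzoyl]oxy}-2-[(2-heptyl-1,3-dioxolan-2-yl)methyl]-6-hydroxybenzoate | COC(=O)c1c(O)cc(OC(=O)c2c(OCc3ccccc3)cc(OCc3ccccc3)cc2CC2(CCCCCCC)OCCO2)cc1CC1(CCCCCCC)OCCO1 | intermediate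
13 | methyl 4-{[2,4-bis(benzyloxy)-6-(2-oxononyl)benzoyl]oxy}-2-hydroxy-6-(2-oxononyl)benzoate | COC(=O)c1c(O)cc(OC(=O)c2c(OCc3ccccc3)cc(OCc3ccccc3)cc2CC(=O)CCCCCCC)cc1CC(=O)CCCCCCC | intermediate
14 | methyl 4-{[2,4-dihydroxy-6-(2-oxononyl)benzoyl]oxy}-2-hydroxy-6-(2-oxononyl)benzoate | CCCCCCCC(=O)Cc1cc(OC(=O)c2c(O)cc(O)cc2CC(=O)CCCCCCC)cc(O)c1C(=O)OC | target

Total step count: 9. Longest linear sequence: 9 steps (steps 1 to 9 lie on one line; compound 9 is used twice, as ring A in step 7 and as the source of ring B in step 5).

Steps most likely to fail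

Step 4. The opened chain may cyclise through its C6 carbanion onto the ester carbon (Claisen mode), or the methyl ester may be hydrolysed while the aldol closure runs, so that ester, acid and acylphloroglucinol form side by side. The fallback takes the ester out of play on purpose. It sets out from 6, which is treated with aqueous KOH at room temperature. The acetate arm is saponified first, and the carboxylate cannot serve as an acyl acceptor, so aldol closure is the only six-membered cyclisation left. Cold acidification to pH 4 should give 2-[(2-heptyl-1,3-dioxolan-2-yl)methyl]-4,6-dihydroxybenzoic acid F1, kept cold to avoid decarboxylation. Selective alkylation of its carboxylate (MeI, KHCO3, DMF, rt; hydrogen carbonate does not deprotonate the phenols) comes back to the route at 9.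

Step 3. Metalation may occur at the CH2 between the pyranone and the dioxolane and not at the methyl group, followed by β-elimination of a ketal oxygen or by carboxylation at the wrong carbon. The fallback installs the two arms in the opposite order, so that no ketal is present during any metalation. It sets out from 1: lateral lithiation (LiN(SiMe3)2, THF, −78 °C) and methoxycarbonylation with 5 should give methyl 2-(6-methyl-4-oxo-4H-pyran-2-yl)acetate F2. Its dianion (LiN(iPr)2, more than 2 equiv, THF, −78 °C) should react at the later-formed, less stabilised methyl-derived carbanion and is acylated with 2 to methyl 2-[4-oxo-6-(2-oxononyl)-4H-pyran-2-yl]acetate F3. Ketalisation (ethylene glycol, TsOH·H2O, benzene, Dean–Stark) comes back to the route at 6.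

Step 1. Proton transfer from the acidic product to the carbanion may stall the acylation, and the carbanion may condense with unmetalated pyranone, so that conversion of the ester stays incomplete. The fallback replaces acylation by addition and oxidation. It sets out from 1: the same lithiated species adds to octanal at −78 °C, a step whose alkoxide product does not quench the carbanion, to give racemic 2-(2-hydroxynonyl)-6-methyl-4H-pyran-4-one F4. Oxidation with Dess–Martin periodinane (NaHCO3, CH2Cl2, rt) comes back to the route at 3.

Further compounds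
F1 | step 4 | 2-[(2-heptyl-1,3-dioxolan-2-yl)methyl]-4,6-dihydroxybenzoic acid | OC(=O)c1c(O)cc(O)cc1CC1(CCCCCCC)OCCO1
F2 | step 3 | methyl 2-(6-methyl-4-oxo-4H-pyran-2-yl)acetate | COC(=O)CC1=CC(=O)C=C(C)O1
F3 | step 3 | methyl 2-[4-oxo-6-(2-oxononyl)-4H-pyran-2-yl]acetate | COC(=O)CC1=CC(=O)C=C(CC(=O)CCCCCCC)O1
F4 | step 1 | 2-(2-hydroxynonyl)-6-methyl-4H-pyran-4-one (racemic) | CC1=CC(=O)C=C(CC(O)CCCCCCC)O1
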